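**Plan**

- Retrosynthesis (carotenoid numbering: ring C2 carries isopropenyl, C5 carries CH3 and OH, C6 carries the polyene): cut C11=C12 (Wittig: cyclopentyl C15 phosphonium salt + acyclic C25 aldehyde), then C11'=C12' (acyclic C15 salt + C10 dialdehyde), then C9–C10 and C7=C8 back to a C10 ring aldehyde.
- The cyclopentane is cut at C4–C5 and C2–C6 in one operation: a [3+2] union of isopropenylcyclopropane (C2–C3–C4) with the C=C bond of a 6-methyl-1,3-dioxin-4-one (C5=C6, C7 being the lactone carbonyl).
- Feature that allows it: C2 is a ring CH allylic to the exocyclic isopropenyl C=C and followed by two ring CH2 groups, the imprint of a ring-opened vinylcyclopropane; O–C5(CH3)–C6–C7 is a masked acetoacetate whose oxygen and carboxyl carbon are cis on the ring, as a fused six-membered acetal lactone demands.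
- Forward order: chiral dioxinone from (S)-3-hydroxybutanoic acid; thiyl-radical [3+2] annulation closes the five-membered ring; hydride removes the acetal; ring side C10 to C13 to C15; acyclic side C15 + C10; the halves are joined last.
- Stereochemistry: the acetal carbon (from the chiral-pool acid) directs the radical to one face and sets C5; the cis-fused lactone fixes C6 relative to C5; exo ring closure sets C2 trans to C7; E double bonds come from HWE and Wittig steps with crystallisation and thermal equilibration.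

Key step: step 4

Assumption: the alkyl radical attacks the dioxinone on the face anti to tert-butyl, the sense known for cuprates and for hydrogen on this ring, which is why the (S) acid is chosen; pseudoionone is taken as its (3E,5E) isomer.

**Route**

Step 1
Reactants: 1 (S)-3-hydroxybutanoic acid
Product: 2 (2S,6S)-2-tert-butyl-6-methyl-1,3-dioxan-4-one (cis)
Conditions: t-BuCHO, TsOH (cat.), CH2Cl2, reflux, azeotropic removal of water; recrystallise
Reagents that add atoms: pivalaldehyde, CC(C)(C)C=O
Why: Acid-catalysed acetalisation under thermodynamic control should place tert-butyl and methyl both equatorial, so the (S) centre of 1 sets the acetal carbon as (S).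

Step 2
Reactants: 2 (2S,6S)-2-tert-butyl-6-methyl-1,3-dioxan-4-one
Product: 6 (S)-2-tert-butyl-6-methyl-4H-1,3-dioxin-4-one, via lithium enolate 3 (not isolated), via selenide 4 (not isolated), via selenoxide 5 (not isolated)
Conditions: LiN(iPr)2, THF, −78 °C; PhSeBr, −78 °C; then H2O2, pyridine, CH2Cl2, 0 °C to rt
Reagents that add atoms: none
Why: Enolate selenenylation trans to the 6-methyl group followed by selenoxide syn-elimination (selenium is cis to H-6) should give the enoate; the carbinol centre is erased while the acetal carbon keeps the chirality (self-regeneration of a stereocentre).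

Step 3
Reactants: 7 cyclopropyl methyl ketone
Product: 8 isopropenylcyclopropane (2-cyclopropylprop-1-ene)
Conditions: Ph3PCH3Br, KOC(CH3)3, DMSO, rt to 50 °C; product distilled from the flask
Reagents that add atoms: methyltriphenylphosphonium bromide (as its ylide), C[P+](c1ccccc1)(c1ccccc1)c1ccccc1.[Br-]
Why: Wittig methylenation of a methyl ketone; the volatile hydrocarbon should be separable from the phosphine oxide by distillation.

Step 4
Reactants: 6 (S)-2-tert-butyl-6-methyl-4H-1,3-dioxin-4-one; 8 isopropenylcyclopropane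
Product: 11 (2S,4aS,5R,7aR)-2-tert-butyl-7a-methyl-5-(prop-1-en-2-yl)hexahydrocyclopenta[d][1,3]dioxin-4-one, via homoallyl radical 9 (not isolated), via lactone α-radical 10 (not isolated)
Conditions: 8 (3 equiv), PhSSPh (20 mol %), AIBN (10 mol %, in portions), PhH (1 M in 6), sealed tube, 80 °C
Reagents that add atoms: none
Why: Proposed new method: PhS• (from PhSSPh and AIBN) adds to the CH2 terminus of 8, the cyclopropylcarbinyl radical opens to the primary homoallyl radical 9, 9 adds to C6 of 6 (the β-carbon of the enoate) to give the lactone α-radical 10, and 10 closes onto the allyl sulfide carbon and expels PhS•, which carries the chain and lets the isopropenyl group reappear. The closest known reaction type is the thiyl-radical-catalysed [3+2] annulation of vinylcyclopropanes with acrylates, and attack of an alkyl radical on an oxygen-bearing β-carbon has its analogy in β-alkoxyacrylate radical cyclisations, but a 1,3-dioxin-4-one has not served as the two-carbon partner and the fully substituted carbinol carbon should make the addition slower. The cyclopentane closes by 5-exo-trig attack of 10 on the trisubstituted alkene, followed by β-scission of the C–S bond. C7a (the carbinol carbon) is set by approach of 9 anti to the tert-butyl group of the sofa-shaped dioxinone, C4a by the cis fusion that a five-membered ring must adopt on the six-membered lactone, and C5 by the pseudo-equatorial, exo position of the bulky alkene terminus in the chair-like transition state, which puts the isopropenyl group trans to the lactone carbonyl carbon. The step needs β-regioselective addition (secured by the stabilised α-carbonyl radical that only this mode gives), chain propagation faster than capture of 9 by the disulfide (secured by catalytic PhSSPh and a high concentration of 6), and exo closure (secured by the convex shape of the forming cis-bicycle).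

Step 5
Reactants: 11 (2S,4aS,5R,7aR)-2-tert-butyl-7a-methyl-5-(prop-1-en-2-yl)hexahydrocyclopenta[d][1,3]dioxin-4-one
Product: 12 (1R,2R,3R)-2-(hydroxymethyl)-1-methyl-3-(prop-1-en-2-yl)cyclopentan-1-ol
Conditions: LiAlH4, THF, 0 °C to rt; H2O, aq NaOH
Reagents that add atoms: none
Why: Hydride reduction of the acylal lactone opens the ring at the carbonyl, the hemiacetal left behind collapses to pivalaldehyde (reduced to neopentyl alcohol) and the tertiary alcohol is freed, with no stereocentre touched.

Step 6
Reactants: 12 (1R,2R,3R)-2-(hydroxymethyl)-1-methyl-3-(prop-1-en-2-yl)cyclopentan-1-ol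
Product: 13 (1S,2R,5R)-2-hydroxy-2-methyl-5-(prop-1-en-2-yl)cyclopentane-1-carbaldehyde
Conditions: TEMPO (cat.), PhI(OAc)2, CH2Cl2, rt
Reagents that add atoms: none
Why: Oxoammonium oxidation is selective for the primary alcohol (the tertiary one cannot be oxidised); the formyl group sits trans to both neighbouring carbon substituents, the arrangement expected at equilibrium, so the α-centre should hold.

Step 7
Reactants: 13 (1S,2R,5R)-2-hydroxy-2-methyl-5-(prop-1-en-2-yl)cyclopentane-1-carbaldehyde
Product: 14 (3E)-4-[(1S,2R,5R)-2-hydroxy-2-methyl-5-(prop-1-en-2-yl)cyclopentyl]but-3-en-2-one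
Conditions: (MeO)2P(O)CH2C(O)CH3, LiCl, iPr2NEt, MeCN, rt
Reagents that add atoms: dimethyl (2-oxopropyl)phosphonate, CC(=O)CP(=O)(OC)OC
Why: Horner–Wadsworth–Emmons olefination with LiCl and an amine base is mild enough for a free β-hydroxy aldehyde and should give the (E)-enone from the stabilised phosphonate anion.

Step 8
Reactants: 14 (3E)-4-[(1S,2R,5R)-2-hydroxy-2-methyl-5-(prop-1-en-2-yl)cyclopentyl]but-3-en-2-one
Product: 15 (1E)-1-[(1S,2R,5R)-2-hydroxy-2-methyl-5-(prop-1-en-2-yl)cyclopentyl]-3-methylpenta-1,4-dien-3-ol (both C3 epimers)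
Conditions: CH2=CHMgBr (3 equiv), THF, −78 to 0 °C; aq NH4Cl
Reagents that add atoms: vinylmagnesium bromide, C=C[Mg]Br
Why: 1,2-Addition of a vinyl Grignard reagent to the enone (one equivalent is spent on the hydroxyl group); the new carbinol centre is a mixture, which does not matter because it becomes planar in step 9.

Step 9
Reactants: 15 (1E)-1-[(1S,2R,5R)-2-hydroxy-2-methyl-5-(prop-1-en-2-yl)cyclopentyl]-3-methylpenta-1,4-dien-3-ol
Product: 16 [(2E,4E)-5-[(1S,2R,5R)-2-hydroxy-2-methyl-5-(prop-1-en-2-yl)cyclopentyl]-3-methylpenta-2,4-dien-1-yl]triphenylphosphonium bromide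
Conditions: PPh3·HBr, MeOH, rt; crystallise
Reagents that add atoms: triphenylphosphine hydrobromide, Br.c1ccc(cc1)P(c1ccccc1)c1ccccc1
Why: Ionisation of the bis-allylic tertiary alcohol and capture of the pentadienyl cation by PPh3 at its unhindered terminus (allylic transposition, as in the vinyl carbinol to C15 salt conversion of ionone chemistry) should give the (2E,4E) salt, enriched by crystallisation, while the non-allylic ring alcohol is not ionised.

Step 10
Reactants: 17 (3E,5E)-pseudoionone
Product: 18 (4E,6E)-3,7,11-trimethyldodeca-1,4,6,10-tetraen-3-ol (racemic)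
Conditions: CH2=CHMgBr, THF, 0 °C; aq NH4Cl
Reagents that add atoms: vinylmagnesium bromide, C=C[Mg]Br
Why: 1,2-Addition of a vinyl Grignard reagent to the dienone carbonyl, the standard entry to the acyclic C15 unit.

Step 11
Reactants: 18 (4E,6E)-3,7,11-trimethyldodeca-1,4,6,10-tetraen-3-ol
Product: 19 [(2E,4E,6E)-3,7,11-trimethyldodeca-2,4,6,10-tetraen-1-yl]triphenylphosphonium bromide
Conditions: PPh3·HBr, MeOH, rt; crystallise
Reagents that add atoms: triphenylphosphine hydrobromide, Br.c1ccc(cc1)P(c1ccccc1)c1ccccc1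
Why: The same ionisation and terminal capture by PPh3 as in step 9; crystallisation should remove (Z) isomers, including any that stem from (5Z)-pseudoionone.

Step 12
Reactants: 19 [(2E,4E,6E)-3,7,11-trimethyldodeca-2,4,6,10-tetraen-1-yl]triphenylphosphonium bromide; 20 (2E,4E,6E)-2,7-dimethylocta-2,4,6-trienedial
Product: 22 (2E,4E,6E,8E,10E,12E,14E)-2,7,11,15,19-pentamethylicosa-2,4,6,8,10,12,14,18-octaenal, via ylide 21 (not isolated)
Conditions: 20 (3 equiv), NaOCH3, MeOH/CH2Cl2, 0 °C to rt, slow addition of 19; then reflux in heptane, crystallise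
Reagents that add atoms: none
Why: Wittig olefination of the semi-stabilised polyenyl ylide with an excess of the symmetric dialdehyde should stop at mono-condensation, and the new C11'=C12' bond should equilibrate to E on heating.

Step 13
Reactants: 16 [(2E,4E)-5-[(1S,2R,5R)-2-hydroxy-2-methyl-5-(prop-1-en-2-yl)cyclopentyl]-3-methylpenta-2,4-dien-1-yl]triphenylphosphonium bromide; 22 (2E,4E,6E,8E,10E,12E,14E)-2,7,11,15,19-pentamethylicosa-2,4,6,8,10,12,14,18-octaenal
Product: 24 (2R,5R,6S)-1,16-didehydro-2,6-cyclolycopen-5-ol (all-E), via ylide 23 (not isolated)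
Conditions: NaOCH3, MeOH/CH2Cl2, rt, dark, Ar; then reflux in heptane, crystallise
Reagents that add atoms: none
Why: Wittig olefination forms C11=C12 with the free tertiary alcohol tolerated; the unhindered (Z) isomer should equilibrate thermally to all-E, and the three ring stereocentres are remote from the reaction site.

**Compound list**

1 | (S)-3-hydroxybutanoic acid | C[C@H](O)CC(=O)O | starting material
2 | (2S,6S)-2-tert-butyl-6-methyl-1,3-dioxan-4-one (cis) | C[C@H]1CC(=O)O[C@@H](C(C)(C)C)O1 | intermediate
3 | lithium enolate of 2 (formed in the flask in step 2) | C[C@H]1C=C(O[Li])O[C@@H](C(C)(C)C)O1 | intermediate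
4 | (2S,5S,6S)-2-tert-butyl-6-methyl-5-(phenylselanyl)-1,3-dioxan-4-one, selenium trans to the 6-methyl group (formed in the flask in step 2) | C[C@H]1[C@H]([Se]c2ccccc2)C(=O)O[C@@H](C(C)(C)C)O1 | intermediate
5 | selenoxide of 4 (formed in the flask in step 2) | C[C@H]1[C@H]([Se](=O)c2ccccc2)C(=O)O[C@@H](C(C)(C)C)O1 | intermediate
6 | (S)-2-tert-butyl-6-methyl-4H-1,3-dioxin-4-one | CC1=CC(=O)O[C@@H](C(C)(C)C)O1 | intermediate
7 | cyclopropyl methyl ketone (1-cyclopropylethan-1-one) | CC(=O)C1CC1 | starting material
8 | isopropenylcyclopropane (2-cyclopropylprop-1-ene) | CC(=C)C1CC1 | intermediate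
9 | 4-methyl-5-(phenylsulfanyl)pent-3-en-1-yl radical, E/Z mixture (formed in the flask in step 4) | [CH2]CC=C(C)CSc1ccccc1 | intermediate
10 | (2S)-2-tert-butyl-6-methyl-6-[4-methyl-5-(phenylsulfanyl)pent-3-en-1-yl]-4-oxo-1,3-dioxan-5-yl radical, new chain trans to tert-butyl (formed in the flask in step 4) | CC(CSc1ccccc1)=CCC[C@@]1(C)O[C@H](C(C)(C)C)OC(=O)[CH]1 | intermediate
11 | (2S,4aS,5R,7aR)-2-tert-butyl-7a-methyl-5-(prop-1-en-2-yl)hexahydrocyclopenta[d][1,3]dioxin-4-one (cis-fused; isopropenyl trans to the lactone carbonyl carbon; tert-butyl cis to the 7a-methyl) | CC(=C)[C@@H]1CC[C@@]2(C)O[C@H](C(C)(C)C)OC(=O)[C@@H]12 | intermediate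
12 | (1R,2R,3R)-2-(hydroxymethyl)-1-methyl-3-(prop-1-en-2-yl)cyclopentan-1-ol | CC(=C)[C@@H]1CC[C@@](C)(O)[C@H]1CO | intermediate
13 | (1S,2R,5R)-2-hydroxy-2-methyl-5-(prop-1-en-2-yl)cyclopentane-1-carbaldehyde | CC(=C)[C@@H]1CC[C@@](C)(O)[C@H]1C=O | intermediate
14 | (3E)-4-[(1S,2R,5R)-2-hydroxy-2-methyl-5-(prop-1-en-2-yl)cyclopentyl]but-3-en-2-one | CC(=C)[C@@H]1CC[C@@](C)(O)[C@H]1/C=C/C(C)=O | intermediate
15 | (1E)-1-[(1S,2R,5R)-2-hydroxy-2-methyl-5-(prop-1-en-2-yl)cyclopentyl]-3-methylpenta-1,4-dien-3-ol (both C3 epimers) | CC(=C)[C@@H]1CC[C@@](C)(O)[C@H]1/C=C/C(C)(O)C=C | intermediate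
16 | [(2E,4E)-5-[(1S,2R,5R)-2-hydroxy-2-methyl-5-(prop-1-en-2-yl)cyclopentyl]-3-methylpenta-2,4-dien-1-yl]triphenylphosphonium bromide | CC(=C)[C@@H]1CC[C@@](C)(O)[C@H]1/C=C/C(C)=C/C[P+](c1ccccc1)(c1ccccc1)c1ccccc1.[Br-] | intermediate
17 | (3E,5E)-pseudoionone ((3E,5E)-6,10-dimethylundeca-3,5,9-trien-2-one) | CC(=O)/C=C/C=C(\C)CCC=C(C)C | starting material
18 | (4E,6E)-3,7,11-trimethyldodeca-1,4,6,10-tetraen-3-ol (racemic) | C=CC(C)(O)/C=C/C=C(\C)CCC=C(C)C | intermediate
19 | [(2E,4E,6E)-3,7,11-trimethyldodeca-2,4,6,10-tetraen-1-yl]triphenylphosphonium bromide | CC(C)=CCC/C(C)=C/C=C/C(C)=C/C[P+](c1ccccc1)(c1ccccc1)c1ccccc1.[Br-] | intermediate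
20 | (2E,4E,6E)-2,7-dimethylocta-2,4,6-trienedial | O=C/C(C)=C/C=C/C=C(C)/C=O | starting material
21 | ylide of 19 (formed in the flask in step 12) | CC(C)=CCC/C(C)=C/C=C/C(C)=C/C=P(c1ccccc1)(c1ccccc1)c1ccccc1 | intermediate
22 | (2E,4E,6E,8E,10E,12E,14E)-2,7,11,15,19-pentamethylicosa-2,4,6,8,10,12,14,18-octaenal (acyclic C25 aldehyde) | O=C/C(C)=C/C=C/C=C(C)/C=C/C=C(C)/C=C/C=C(\C)CCC=C(C)C | intermediate
23 | ylide of 16 (formed in the flask in step 13) | CC(=C)[C@@H]1CC[C@@](C)(O)[C@H]1/C=C/C(C)=C/C=P(c1ccccc1)(c1ccccc1)c1ccccc1 | intermediate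
24 | (2R,5R,6S)-1,16-didehydro-2,6-cyclolycopen-5-ol, all-E; (1R,2S,3R)-1-methyl-3-(prop-1-en-2-yl)-2-[(1E,3E,5E,7E,9E,11E,13E,15E,17E,19E)-3,7,12,16,20,24-hexamethylpentacosa-1,3,5,7,9,11,13,15,17,19,23-undecaen-1-yl]cyclopentan-1-ol | C=C(C)[C@@H]1CC[C@@](C)(O)[C@H]1/C=C/C(C)=C/C=C/C(C)=C/C=C/C=C(C)/C=C/C=C(C)/C=C/C=C(\C)CCC=C(C)C | target

**Count**

Total step count: 13. Longest linear sequence: 9 steps (1, 2, 4, 5, 6, 7, 8, 9, 13).

**Steps most likely to fail**

Step 4 (Proposed new method). Addition of the primary radical to the hindered, oxygen-bearing alkene carbon may be too slow, so that capture by the disulfide or hydrogen abstraction from the allylic methyl group takes over; facial or exo selectivity may also be poor. The fallback uses known chiral-pool chemistry and gives up both partners of step 4, so it cannot set out from a numbered compound. It sets out from commercial (4R)-limonene 1,2-oxide F1 and comes back to the route at 13, so that steps 1 to 6 fall away. Cleavage of the epoxide with H5IO6 (THF/H2O, 0 °C) should give (3R)-6-oxo-3-(prop-1-en-2-yl)heptanal F2, in which the carbon that becomes C2 already has the (R) configuration. An amine-catalysed intramolecular aldol addition of the aldehyde α-carbon to the methyl ketone (L-proline, DMF, rt, stopped before loss of water) should then close the C5–C6 bond and give 13; the isomer with the formyl group trans to both carbon neighbours is the one expected at equilibrium.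

Step 7. Retro-aldol opening of the ring or loss of water from the free β-hydroxy aldehyde may occur under the basic olefination, or the hindered formyl group may react too slowly. The fallback sets out from 13 and comes back at 16, replacing steps 7 to 9 by a protected C5 homologation. Silylation of the tertiary alcohol (N-(trimethylsilyl)imidazole, CH2Cl2, rt) should give (1S,2R,5R)-2-methyl-5-(prop-1-en-2-yl)-2-[(trimethylsilyl)oxy]cyclopentane-1-carbaldehyde F3. Horner–Wadsworth–Emmons reaction with triethyl 3-methyl-4-phosphonocrotonate (LiN(SiMe3)2, THF, −78 to 0 °C) should give ethyl (2E,4E)-3-methyl-5-[(1S,2R,5R)-2-methyl-5-(prop-1-en-2-yl)-2-[(trimethylsilyl)oxy]cyclopentyl]penta-2,4-dienoate F4. Reduction with iBu2AlH (CH2Cl2, −78 °C) should give (2E,4E)-3-methyl-5-[(1S,2R,5R)-2-methyl-5-(prop-1-en-2-yl)-2-[(trimethylsilyl)oxy]cyclopentyl]penta-2,4-dien-1-ol F5. PPh3·HBr in MeOH should then convert F5 into 16, the silyl ether being cleaved in the acidic methanol.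

Step 9. After ionisation of the bis-allylic alcohol, loss of the ring proton next to the cation or internal capture by the ring hydroxyl may outrun capture by the phosphine. The fallback sets out from 15 (and uses 22) and comes back at the target 24, replacing steps 9 and 13 by a coupling with reversed roles. Babler oxidation of 15 (pyridinium chlorochromate, CH2Cl2, rt; oxidative 1,3-transposition of the tertiary vinyl carbinol) should give (2E,4E)-5-[(1S,2R,5R)-2-hydroxy-2-methyl-5-(prop-1-en-2-yl)cyclopentyl]-3-methylpenta-2,4-dienal F6. On the robust acyclic fragment, NaBH4 (MeOH/THF, 0 °C) should reduce 22 to (2E,4E,6E,8E,10E,12E,14E)-2,7,11,15,19-pentamethylicosa-2,4,6,8,10,12,14,18-octaen-1-ol F7, and PPh3·HBr (MeOH, rt) should give [(2E,4E,6E,8E,10E,12E,14E)-2,7,11,15,19-pentamethylicosa-2,4,6,8,10,12,14,18-octaen-1-yl]triphenylphosphonium bromide F8. NaOCH3 should convert F8 into its ylide F9, which should react with F6 in a Wittig reaction to give 24 after thermal equilibration.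

**Further compounds**

F1 | step 4 | (4R)-limonene 1,2-oxide (commercial mixture of cis and trans epoxides) | CC12OC1C[C@H](C(C)=C)CC2
F2 | step 4 | (3R)-6-oxo-3-(prop-1-en-2-yl)heptanal | O=CC[C@H](C(C)=C)CCC(C)=O
F3 | step 7 | (1S,2R,5R)-2-methyl-5-(prop-1-en-2-yl)-2-[(trimethylsilyl)oxy]cyclopentane-1-carbaldehyde | CC(=C)[C@@H]1CC[C@@](C)(O[Si](C)(C)C)[C@H]1C=O
F4 | step 7 | ethyl (2E,4E)-3-methyl-5-[(1S,2R,5R)-2-methyl-5-(prop-1-en-2-yl)-2-[(trimethylsilyl)oxy]cyclopentyl]penta-2,4-dienoate | CC(=C)[C@@H]1CC[C@@](C)(O[Si](C)(C)C)[C@H]1/C=C/C(C)=C/C(=O)OCC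
F5 | step 7 | (2E,4E)-3-methyl-5-[(1S,2R,5R)-2-methyl-5-(prop-1-en-2-yl)-2-[(trimethylsilyl)oxy]cyclopentyl]penta-2,4-dien-1-ol | CC(=C)[C@@H]1CC[C@@](C)(O[Si](C)(C)C)[C@H]1/C=C/C(C)=C/CO
F6 | step 9 | (2E,4E)-5-[(1S,2R,5R)-2-hydroxy-2-methyl-5-(prop-1-en-2-yl)cyclopentyl]-3-methylpenta-2,4-dienal | CC(=C)[C@@H]1CC[C@@](C)(O)[C@H]1/C=C/C(C)=C/C=O
F7 | step 9 | (2E,4E,6E,8E,10E,12E,14E)-2,7,11,15,19-pentamethylicosa-2,4,6,8,10,12,14,18-octaen-1-ol | OC/C(C)=C/C=C/C=C(C)/C=C/C=C(C)/C=C/C=C(\C)CCC=C(C)C
F8 | step 9 | [(2E,4E,6E,8E,10E,12E,14E)-2,7,11,15,19-pentamethylicosa-2,4,6,8,10,12,14,18-octaen-1-yl]triphenylphosphonium bromide | [Br-].c1ccccc1[P+](c1ccccc1)(c1ccccc1)C/C(C)=C/C=C/C=C(C)/C=C/C=C(C)/C=C/C=C(\C)CCC=C(C)C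
F9 | step 9 | ylide of F8 | c1ccccc1P(c1ccccc1)(c1ccccc1)=C/C(C)=C/C=C/C=C(C)/C=C/C=C(C)/C=C/C=C(\C)CCC=C(C)C
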